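Late in the west run the target barely moved: between 3.5 h and 5.5 h it rose at 0.00500 M h⁻¹, far slower than the 0.164 M h⁻¹ of the first reading, although the target at the last reading stood for 33.8% of the substrate charged.

| flask | substrate | partner | target | time |
|---|---|---|---|---|
| west | 0.500 M | 0.400 M |  |  |
| north | 0.500 M | 0.400 M | 0.250 M |  |
| south-west | 0.750 M | 0.400 M |  |  |
| east | 0.500 M | 1.20 M |  |  |
| south | 2.50 M | 2.00 M |  | 5.5 h |

| west run: time / h | west run: [target] / M | north run: time / h | north run: [target] / M | south-west run: time / h | south-west run: [target] / M | east run: time / h | east run: [target] / M |
|---|---|---|---|---|---|---|---|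
| 0.22 | 0.036 | 0.22 | 0.273 | 0.22 | 0.044 | 0.22 | 0.118 |
| 0.35 | 0.049 | 0.35 | 0.284 | 0.35 | 0.069 | 0.35 | 0.160 |
| 0.55 | 0.072 | 0.55 | 0.289 | 0.55 | 0.103 | 0.55 | 0.197 |
| 0.87 | 0.094 | 0.87 | 0.309 | 0.87 | 0.129 | 0.87 | 0.230 |
| 1.4 | 0.122 | 1.4 | 0.318 | 1.4 | 0.166 | 1.4 | 0.247 |
| 2.2 | 0.145 | 2.2 | 0.335 | 2.2 | 0.191 | 2.2 | 0.240 |
| 3.5 | 0.159 | 3.5 | 0.331 | 3.5 | 0.207 | 3.5 | 0.222 |
| 5.5 | 0.169 | 5.5 | 0.336 | 5.5 | 0.216 | 5.5 | 0.207 |

(scatter of a reading: 0.003 M)

- Overall: substrate + partner -> target.
- Constant volume, constant temperature.
- "The second partner" is partner.
- An order is taken over about fifteen percent of the charge, up and down.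

- how the opening rate goes with [substrate] round the charge of the west run: the exponent of the rate at two percent of substrate gone to target (one fixed amount of target, the same in the runs compared)
- how the opening rate goes with [partner] round the charge of the west run: the exponent of the rate at two percent of substrate gone to target
- target in the south run at 5.5 h, as a share of the substrate charged

So I wrote the balance of partner, the limiting reagent of the west run (0.400 M against 0.500 M of substrate). I let partner leave by two routes, into target at a rate proportional to [substrate][partner] and into loss at a rate proportional to [partner], and I took [partner] as negligible at the last reading. Dividing one route by the other and integrating gave: partner charged = target made + c·ln([substrate] charged / [substrate] at the end). The west run gave c = 0.560 M, the break-even substrate, which is the [substrate] at which the two routes run equally fast. The south-west run, with a different charge of substrate, gave 0.542 M by the same balance, and I trusted this agreement for flasks low in target.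

The north run parted from them: it gained 0.0860 M and gave 1.66 M, a factor of 2.96 above the west value. The balance counts target that stays, but in the east run target fell from 0.247 M at 1.4 h to 0.207 M at 5.5 h. I therefore read c as growing with the target present, since the north run started at 0.250 M, more than the 0.169 M the west run ended with. The low value was the one that cheated for a flask rich in target.

Scaling the west opening rate with both charges, I estimated that the south run passes 0.250 M of target in 0.0611 h, far shorter than its 5.5 h, so I used the north value. The balance then closed at 1.07 M of target, 42.8% of the substrate charged, whereas the west value gave 60.0%.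

The forecast gave orders of 0.8 in substrate and 1.2 in partner and a south share of 42%, of which it said “This is a rough estimate.”

The south run gave 44.7% of the substrate charged as target at 5.5 h, with orders of 1.0 in substrate and 1.2 in partner. The steps behind the readings were these:

    substrate + partner → target (0.7092 M⁻¹ h⁻¹)
    substrate + 2 partner → target + partner (0.4284 M⁻² h⁻¹)
    target + partner → side product (0.5364 M⁻¹ h⁻¹)
    partner → lost reagent (0.2027 h⁻¹)

The turning of target + partner into side product moves the readings by 27 in units of the scatter, root mean square. Read back through the balance, the south run's 1.12 M of target gives a break-even substrate of 1.49 M, higher than the west run's 0.560 M and lower than the north run's 1.66 M.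

(The numbers in the tables stem from a simulated flask on assumed constants.)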